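We have two questions on each of two flasks. Sunday's and Thursday's are the same recipe, read at 40 min and at 80 min.

| setting | amber | ochre | red | Sunday's | Thursday's |
|---|---|---|---|---|---|
| substrate | 0.50 M | 1.1 M | 0.75 M | 0.75 M | 0.75 M |
| reagent | 1.1 equiv | 1.1 equiv | 0.55 equiv | 1.10 equiv | 1.10 equiv |
| remark | run made earlier | run made earlier | run made earlier |  |  |
| time |  |  |  | 40 min | 80 min |

| run | time / min | substrate / % | intermediate A / % | side product / % | intermediate B / % | target / % |
|---|---|---|---|---|---|---|
| amber | 1.50 | 96.9 | 1.7 | 0.4 | 0.9 | 0 |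
| amber | 5.00 | 91.4 | 7.2 | 0.1 | 1.6 | 0 |
| amber | 10.0 | 84.1 | 11.7 | 0.5 | 2.7 | 0 |
| amber | 15.0 | 77.8 | 15.3 | 0.8 | 4.1 | 0 |
| amber | 20.0 | 72.9 | 20.7 | 1.5 | 4.6 | 0.2 |
| amber | 25.0 | 67.5 | 24.1 | 2.7 | 5.0 | 1.3 |
| amber | 30.0 | 63.6 | 26.3 | 3.5 | 5.7 | 0.3 |
| ochre | 5.00 | 84.3 | 13.4 | 0.4 | 0.9 | 0.3 |
| ochre | 10.0 | 73.3 | 21.9 | 0.9 | 2.2 | 0.7 |
| ochre | 15.0 | 64.0 | 30.1 | 1.1 | 3.4 | 0.6 |
| ochre | 20.0 | 56.2 | 35.3 | 3.5 | 3.4 | 1.1 |
| ochre | 25.0 | 49.9 | 39.0 | 4.1 | 4.4 | 0.1 |
| ochre | 30.0 | 44.8 | 42.2 | 6.5 | 4.1 | 1.3 |
| red | 2.50 | 95.9 | 2.4 | 0.8 | 1.5 | 0.3 |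
| red | 5.00 | 93.8 | 3.9 | 1.1 | 1.8 | 0.6 |
| red | 10.0 | 87.5 | 8.8 | 0 | 2.8 | 0.8 |
| red | 15.0 | 82.8 | 12.0 | 1.2 | 4.1 | 0 |
| red | 30.0 | 71.3 | 19.2 | 1.9 | 6.4 | 0.3 |

(scatter of a reading: 0.5 percentage points)

1. which of these there is most of at the end, counted by the substrate in it, Sunday's (intermediate A / intermediate B / side product / substrate)
2. which of these there is most of at the end, counted by the substrate in it, Thursday's (intermediate A / intermediate B / side product / substrate)
3. the largest of these amounts at the end, in percent of the substrate charged, Sunday's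
4. the largest of these amounts at the end, in percent of the substrate charged, Thursday's



Amber and ochre charge reagent and substrate almost equally. For such a charge the bench rule of a second-order reaction says that one over the fraction of substrate left, less one, rises in a straight line with concentration times time. Ochre's last reading gives a rise of 0.0373 M⁻¹ min⁻¹ per unit of that product, and we call this the second-order slope, an apparent rate constant. Amber's last reading gives 0.0382 M⁻¹ min⁻¹, though its concentration is lower.

Sunday's product is 30.0 M·min, smaller than ochre's last 33.0 M·min, so the rule stays inside the readings and leaves 47.2 % substrate. Thursday's product is 1.82 times ochre's last. That is the border: no run reaches it, so 30.9 % is an extrapolation.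

Intermediate A is what remains of the consumed substrate after two corrections, and neither is small. We hold intermediate B at amber's last 5.7 %. Side product stood at 0.154 of intermediate A in ochre at 30.0 min, and we let this ratio grow with time. That gives 39.1 % intermediate A on Sunday's and 45.0 % on Thursday's. So we expect substrate to lead on Sunday's and intermediate A on Thursday's.

The forecast names substrate at 47 % for Sunday's and intermediate A at 43 % for Thursday's, saying “A has plateaued here”, and its Thursday's figure lies below our 45.0 %.

Sunday's flask gives substrate at 46.6 %. Thursday's flask gives intermediate A at 41.9 %.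

    reagent + target → over-reaction product (k = 0.0600 M⁻¹ min⁻¹)
    substrate ⇌ intermediate B (K = 0.550, k = 0.00340 min⁻¹)
    intermediate C → target (k = 0.0860 min⁻¹)
    intermediate A → side product (k = 0.00710 min⁻¹)
    substrate + reagent → intermediate A (k = 0.0260 M⁻¹ min⁻¹)
    intermediate B ⇌ intermediate C (K = 0.700, k = 0.0210 min⁻¹)

On Sunday's flask, substrate has a half-life of 32 min by its reaction with reagent at the charged concentrations, shorter than the 3.4 h of its forward passing into intermediate B. Thursday's 27.7 % of substrate, read back through the rule, gives a slope of 0.0436 M⁻¹ min⁻¹, steeper than 0.0373 M⁻¹ min⁻¹. The same flask read at 30 min has a product of 22.5 M·min, where the slope 0.0373 M⁻¹ min⁻¹ leaves 54.3 % and the flask holds 54.6 % substrate.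

The earlier runs and the new flask were computed with constants of no real substance; noise was put on by code.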